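The constants are assumed; the rest is arithmetic.

Amounts first: north-west holds its whole charge from the start, south-east receives the same substrate steadily over the run, and the two look nearly alike.

    partner + first product → double product + by-product (k1 = 6.13 M⁻¹ s⁻¹)
    double product → over-reaction product (k2 = 0.0227 s⁻¹)
    first product + capture agent → trapped intermediate (k3 = 498 M⁻¹ s⁻¹)
    partner + double product → triple product + by-product (k4 = 25.2 M⁻¹ s⁻¹)
    substrate + double product ⇌ idle adduct, settled at all times (K5 = 1260 M⁻¹)
    substrate + partner → first product + by-product (k6 = 17.0 M⁻¹ s⁻¹)

| setting | north-west | south-east | west | north |
|---|---|---|---|---|
| substrate | 1.0 mM | 1.0 mM (fed, over 30.0 s) | 1.0 mM | 1.0 mM |
| partner | 1.10 mM | 1.10 mM | 1.10 mM | 1.10 mM (fed, over 30.0 s) |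
| capture agent | 0.0200 mM | 0.0200 mM | 0.0200 mM | 0.0200 mM |
| time | 30 s | 30 s |  | 30 s |
| remark | everything together in a closed stirred flask, run for 30 s | a stirred flask in which substrate is dosed at a steady rate over 30.0 s without added volume, worked up at 30 s | a single well-mixed tank run continuously and read at steady state, 30 s in it on average | a stirred flask in which partner is dosed at a steady rate over 30.0 s without added volume, worked up at 30 s |

- a species is counted by the substrate in it: one idle adduct counts as two
- amounts and yields of double product count idle adduct too
- the stated concentrations are those of everything mixed, before any reaction; amounts are the same in each set-up
- the feed brings no volume worth counting
- in an amount of double product, one idle adduct counts as one double product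
- run time (north-west): 30 s

* the set-up with the highest share of double product in all that became double product or triple product or trapped intermediate or over-reaction product, at the outlet or at the end ("none" if the first two lie within 2 percentage points) (north-west / south-east / west / north / none)
* share of double product in all that became double product or triple product or trapped intermediate or over-reaction product, at the outlet or at the end, north-west
* share of double product in all that became double product or triple product or trapped intermediate or over-reaction product, at the outlet or at the end, south-east
* share of double product in all that became double product or triple product or trapped intermediate or over-reaction product, at the outlet or at the end, west
* share of double product in all that became double product or triple product or trapped intermediate or over-reaction product, at the outlet or at the end, north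

I compared these two flasks by counting turnovers, with amounts as fractions of the charge. In north-west the step of substrate with partner has 0.561 turnovers in the run, so I took 0.359 of the substrate as converted. First product then averages that figure divided by 2, or 0.180. Multiplying this mean by the capture constant, the substrate charge and the run time gave 2.68, the trap turnovers: the time constants lived through by the capture agent in its pseudo-first-order decay. I therefore expected 0.932 of the agent spent, which is nearly all, and trapped intermediate at 0.0186 of the substrate charge.

Double product made came to 0.0298. Over-reaction and the step to triple product act on its free form over a mean age of a third of the run, and I kept 0.777 of it. That gave north-west 47.8%.

In south-east I took 0.219 converted, with first product averaging that divided by 3, so the trap turnovers were 1.09, fewer than in north-west. Its double product per trapped intermediate, 0.990, was below the 1.60 of north-west, because I reckoned 0.664 of the capture agent spent in south-east, less than in north-west. Assuming the same survival, I reckoned south-east at 38.7%.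

The forecast chose north-west, with 45%, 41%, 41% and 38% for north-west, south-east, west and north, saying “the batch flask builds first product fastest”. My figure for north-west is above its value, and mine for south-east is below.

The simulation put north-west first, with 46.8%, against 40.8% for west, 39.8% for south-east and 35.4% for north. North-west kept 6.2% of its capture agent, against 6.86% from the trap turnovers. The neighbouring flask, north-west with 0.034 mM of capture agent, has the same count, so I reckoned the same fraction left, trapped intermediate at 0.0317 of the substrate charge, and, assuming the same double product made and the same survival, a share of 37.6%. That flask kept 6.9% of its agent, held 3.17% as trapped intermediate, and gave a share of 36.0%.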